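**Strategy.** The hexasubstituted A ring is made last. Its C5–C8 carbons carry four contiguous oxygens (5-OH, 6-, 7-, 8-OMe), the oxygenation pattern of dimethyl squarate, while C4a=C8a is the unsubstituted C5=C6 bond of a 2-aryl-4H-pyran-4-one. Joining squarate to pyranone C6 gives a 4-methoxy-4-(pyranon-6-yl)-2,3-dimethoxycyclobutenone. Heating it opens the four-membered ring to a dienylketene that closes onto pyranone C5, forging C5–C4a, closing the benzenoid ring and delivering the free chelated 5-OH beside three methoxyls in one operation. The B ring is carried as the bis(benzyl) ether of 2,5-dihydroxy-4-methoxyphenyl and released at the end.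

Key step: step 9

Remark on the chemistry: the target has no stereocentre, so "single enantiomer" requires no stereocontrol. The stereocentres of 13, 14 and 16 are formed racemic and become sp2 carbons in step 9.

**Route**

Step 1
Reactants: 1 2-methoxyhydroquinone
Product: 2 1,4-bis(benzyloxy)-2-methoxybenzene
Conditions: BnBr (2.4 equiv), K2CO3, DMF, 60 °C, argon
Reagents that add atoms: benzyl bromide, BrCc1ccccc1
Why: Williamson ether synthesis on both phenols; air is excluded because the hydroquinone dianion oxidises easily, and benzyl is chosen because it survives all later steps and is removed without touching methyl ethers.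

Step 2
Reactants: 2 1,4-bis(benzyloxy)-2-methoxybenzene
Product: 4 2,5-bis(benzyloxy)-4-methoxybenzaldehyde, via iminium chloride 3 (not isolated)
Conditions: POCl3, DMF, 0 → 70 °C; then ice-water, rt
Reagents that add atoms: DMF, CN(C)C=O; water, O
Why: Vilsmeier–Haack formylation should occur at the one ring position that is para to the methoxy group and ortho to a benzyloxy group (the site attacked in 1,2,4-trialkoxybenzenes), since the other free positions are either activated by a single ortho oxygen or flanked by two substituents.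

Step 3
Reactants: 4 2,5-bis(benzyloxy)-4-methoxybenzaldehyde
Product: 5 2,5-bis(benzyloxy)-4-methoxybenzoic acid
Conditions: NaClO2, NaH2PO4, 2-methyl-2-butene, t-BuOH–THF–H2O, rt
Reagents that add atoms: sodium chlorite, [Na+].[O-]Cl=O
Why: Pinnick oxidation converts the aldehyde to the acid under buffered conditions, and the alkene scavenger removes hypochlorite before it can chlorinate the electron-rich ring.

Step 4
Reactants: 5 2,5-bis(benzyloxy)-4-methoxybenzoic acid
Product: 6 2,5-bis(benzyloxy)-4-methoxybenzoyl chloride
Conditions: (COCl)2, DMF (cat.), CH2Cl2, 0 °C → rt; evaporate, use crude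
Reagents that add atoms: oxalyl chloride, O=C(Cl)C(=O)Cl
Why: DMF-catalysed acid chloride formation with oxalyl chloride is neutral and gives only volatile by-products, so the benzyl ethers are not at risk.

Step 5
Reactants: 6 2,5-bis(benzyloxy)-4-methoxybenzoyl chloride + 7 (E)-4-methoxybut-3-en-2-one
Product: 9 (E)-1-[2,5-bis(benzyloxy)-4-methoxyphenyl]-5-methoxypent-4-ene-1,3-dione, via lithium dienolate 8 (not isolated)
Conditions: 7 (2 equiv), LiHMDS (2 equiv), THF, −78 °C; then 6 in THF, −78 °C; aq NH4Cl
Reagents that add atoms: none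
Why: Claisen-type C-acylation of the kinetic methyl-side lithium enolate by the acid chloride, with the second equivalent of enolate taking up the acidic proton of the 1,3-diketone so that the acylation goes to completion.

Step 6
Reactants: 9 (E)-1-[2,5-bis(benzyloxy)-4-methoxyphenyl]-5-methoxypent-4-ene-1,3-dione
Product: 10 2-[2,5-bis(benzyloxy)-4-methoxyphenyl]-4H-pyran-4-one
Conditions: TFA (cat. to 2 equiv), PhMe, rt
Reagents that add atoms: none
Why: Acid-catalysed cyclocondensation (6-endo oxa-Michael addition of the aryl-ketone enol oxygen to the β-methoxyenone, then loss of methanol) is an established entry to 2-substituted γ-pyranones, and dilute TFA at room temperature leaves aryl benzyl ethers intact.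

Step 7
Reactants: 10 2-[2,5-bis(benzyloxy)-4-methoxyphenyl]-4H-pyran-4-one + 11 dimethyl squarate
Product: 13 rac-4-{6-[2,5-bis(benzyloxy)-4-methoxyphenyl]-4-oxo-4H-pyran-2-yl}-4-hydroxy-2,3-dimethoxycyclobut-2-en-1-one, via 6-lithiopyranone 12 (not isolated)
Conditions: LiTMP (1.05 equiv, from TMPH + n-BuLi), THF, −78 °C, brief; then 11 (1.5 equiv) in THF, −78 °C; aq NH4Cl at −78 °C
Reagents that add atoms: none
Why: Deprotonative lithiation then 1,2-addition to a squarate carbonyl: C6–H is the only sp2 C–H next to the ring oxygen (the counterpart of chromone C2–H, which hindered lithium amides remove at low temperature), the vinyllithium is trapped at once by the excess squarate, and the carbinol centre forms racemic, which is harmless because step 9 flattens it.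

Step 8
Reactants: 13 rac-4-{6-[2,5-bis(benzyloxy)-4-methoxyphenyl]-4-oxo-4H-pyran-2-yl}-4-hydroxy-2,3-dimethoxycyclobut-2-en-1-one
Product: 14 rac-4-{6-[2,5-bis(benzyloxy)-4-methoxyphenyl]-4-oxo-4H-pyran-2-yl}-2,3,4-trimethoxycyclobut-2-en-1-one
Conditions: MeI (excess), Ag2O, MeCN, rt, dark
Reagents that add atoms: iodomethane, CI
Why: Purdie methylation (Ag2O/MeI) etherifies the tertiary carbinol without a strong base that could open the α-hydroxycyclobutenone, and iodomethane is too weak an alkylating agent to attack the pyranone carbonyl oxygen.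

Step 9
Reactants: 14 rac-4-{6-[2,5-bis(benzyloxy)-4-methoxyphenyl]-4-oxo-4H-pyran-2-yl}-2,3,4-trimethoxycyclobut-2-en-1-one
Product: 17 2',5'-bis(benzyloxy)-5-hydroxy-4',6,7,8-tetramethoxyflavone, via dienylketene 15 (not isolated), via cyclohexadienone 16 (not isolated)
Conditions: PhMe (degassed, dilute), reflux, argon
Reagents that add atoms: none
Why: Heating breaks the C1–C4 bond of the cyclobutenone by conrotatory 4π-electrocyclic opening, the C4 methoxy donor turning outward so that the pyranonyl group lies inward, cis to the ketene, in (Z)-dienylketene 15. A thermally allowed disrotatory 6π-electrocyclisation then joins the ketene carbon to pyranone C5 (the nucleophilic β-carbon of the O1–C6=C5 enol ether), closing the six-membered carbocycle across the pyranone C5=C6 bond to give 4aH-dienone 16, whose tautomerisation aromatises the new ring irreversibly. The closest known reaction type is the thermal ring expansion of squarate-derived 4-alkenyl- and 4-heteroaryl-4-alkoxycyclobutenones to mono-O-protected hydroquinones (Moore-type benzannulation). No stereocentre survives: the quaternary carbon of 14 becomes C8 and the transient C4a–H centre of 16 is lost on enolisation. The selectivity needed is inward rotation of the pyranonyl group, secured by the outward preference of the C4 oxygen donor; the closure has only one possible site, and the oxygens are differentiated by construction (carbinol OMe becomes 8-OMe, the squarate methoxyls become 6- and 7-OMe, the ketene oxygen becomes the free chelated 5-OH).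

Step 10
Reactants: 17 2',5'-bis(benzyloxy)-5-hydroxy-4',6,7,8-tetramethoxyflavone
Product: 18 5,2',5'-trihydroxy-6,7,8,4'-tetramethoxyflavone
Conditions: H2 (1 atm), 10% Pd/C, EtOAc–THF, rt; stop after 2 equiv H2; filter and concentrate under argon
Reagents that add atoms: none
Why: Catalytic hydrogenolysis cleaves both aryl benzyl ethers much faster than it reduces the vinylogous-ester C2=C3 bond of the flavone, methyl ethers are untouched, and exclusion of air protects the 2',5'-hydroquinone from oxidation to the quinone.

**Compound list**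

1 | 2-methoxyhydroquinone (2-methoxybenzene-1,4-diol) | COc1cc(O)ccc1O | starting material
2 | 1,4-bis(benzyloxy)-2-methoxybenzene | COc1cc(OCc2ccccc2)ccc1OCc1ccccc1 | intermediate
3 | N-[2,5-bis(benzyloxy)-4-methoxybenzylidene]-N-methylmethanaminium chloride | C[N+](C)=Cc1cc(OCc2ccccc2)c(OC)cc1OCc1ccccc1.[Cl-] | intermediate
4 | 2,5-bis(benzyloxy)-4-methoxybenzaldehyde | COc1cc(OCc2ccccc2)c(C=O)cc1OCc1ccccc1 | intermediate
5 | 2,5-bis(benzyloxy)-4-methoxybenzoic acid | COc1cc(OCc2ccccc2)c(C(=O)O)cc1OCc1ccccc1 | intermediate
6 | 2,5-bis(benzyloxy)-4-methoxybenzoyl chloride | COc1cc(OCc2ccccc2)c(C(=O)Cl)cc1OCc1ccccc1 | intermediate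
7 | (E)-4-methoxybut-3-en-2-one | CO/C=C/C(C)=O | starting material
8 | lithium (E)-4-methoxybuta-1,3-dien-2-olate | C=C(O[Li])/C=C/OC | intermediate
9 | (E)-1-[2,5-bis(benzyloxy)-4-methoxyphenyl]-5-methoxypent-4-ene-1,3-dione (present largely as its enol) | CO/C=C/C(=O)CC(=O)c1cc(OCc2ccccc2)c(OC)cc1OCc1ccccc1 | intermediate
10 | 2-[2,5-bis(benzyloxy)-4-methoxyphenyl]-4H-pyran-4-one | O=c1ccoc(-c2cc(OCc3ccccc3)c(OC)cc2OCc2ccccc2)c1 | intermediate
11 | dimethyl squarate (3,4-dimethoxycyclobut-3-ene-1,2-dione) | COC1=C(OC)C(=O)C1=O | starting material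
12 | 2-[2,5-bis(benzyloxy)-4-methoxyphenyl]-6-lithio-4H-pyran-4-one | [Li]c1cc(=O)cc(-c2cc(OCc3ccccc3)c(OC)cc2OCc2ccccc2)o1 | intermediate
13 | rac-4-{6-[2,5-bis(benzyloxy)-4-methoxyphenyl]-4-oxo-4H-pyran-2-yl}-4-hydroxy-2,3-dimethoxycyclobut-2-en-1-one | COC1=C(OC)C(O)(c2cc(=O)cc(-c3cc(OCc4ccccc4)c(OC)cc3OCc3ccccc3)o2)C1=O | intermediate
14 | rac-4-{6-[2,5-bis(benzyloxy)-4-methoxyphenyl]-4-oxo-4H-pyran-2-yl}-2,3,4-trimethoxycyclobut-2-en-1-one | COC1=C(OC)C(OC)(c2cc(=O)cc(-c3cc(OCc4ccccc4)c(OC)cc3OCc3ccccc3)o2)C1=O | intermediate
15 | (3Z)-4-{6-[2,5-bis(benzyloxy)-4-methoxyphenyl]-4-oxo-4H-pyran-2-yl}-2,3,4-trimethoxybuta-1,3-dien-1-one (pyranonyl cis to the ketene-bearing carbon) | COC(=C=O)/C(OC)=C(/OC)c1cc(=O)cc(-c2cc(OCc3ccccc3)c(OC)cc2OCc2ccccc2)o1 | intermediate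
16 | rac-2-[2,5-bis(benzyloxy)-4-methoxyphenyl]-6,7,8-trimethoxy-4aH-chromene-4,5-dione | COC1=C(OC)C(OC)=C2OC(c3cc(OCc4ccccc4)c(OC)cc3OCc3ccccc3)=CC(=O)C2C1=O | intermediate
17 | 2',5'-bis(benzyloxy)-5-hydroxy-4',6,7,8-tetramethoxyflavone | COc1cc(OCc2ccccc2)c(-c2cc(=O)c3c(O)c(OC)c(OC)c(OC)c3o2)cc1OCc1ccccc1 | intermediate
18 | 5,2',5'-trihydroxy-6,7,8,4'-tetramethoxyflavone (achiral) | COc1cc(O)c(-c2cc(=O)c3c(O)c(OC)c(OC)c(OC)c3o2)cc1O | target

**Summary**

Total step count: 10. Longest linear sequence: 10 steps (1 to 18); 7 and 11 are bought and enter at steps 5 and 7.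

Steps most likely to fail, in order of risk:

Step 7. The 6-lithiopyranone may add to unreacted pyranone before it meets the squarate, or lithiation may occur in part next to the carbonyl (C3/C5) or on the alkoxyarene. The fallback separates metalation from C–C bond formation and sets out from 10. Zincation with a hindered zinc amide (TMPZnCl·LiCl, with or without a Lewis-acid additive, chosen so that the position next to the ring oxygen is metalated) should give the 6-(chlorozincio)pyranone F1, which does not self-condense. Iodolysis should give 2-[2,5-bis(benzyloxy)-4-methoxyphenyl]-6-iodo-4H-pyran-4-one F2, whose regiochemistry can be checked on an isolated compound. Iodine–magnesium exchange with i-PrMgCl·LiCl at about −40 °C should then give the 6-(chloromagnesio)pyranone F3, which is added to dimethyl squarate 11 to return to the route at 13.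

Step 9. Ring closure of the dienylketene onto the carbonyl-bearing pyranone carbon may be slow compared with ketene dimerisation or capture by adventitious nucleophiles, so that the benzannulation gives decomposition instead of the flavone. The fallback is the classical chalcone route, sets out from aldehyde 4 and returns at the target 18. Claisen–Schmidt condensation of 4 with 2'-hydroxy-3',4',5',6'-tetramethoxyacetophenone F4 (a known building block of polymethoxyflavone synthesis, taken as purchasable; KOH, EtOH) should give the 2'-hydroxychalcone F5. Oxidative cyclisation with catalytic iodine in DMSO at about 120 °C should give 2',5'-bis(benzyloxy)-4',5,6,7,8-pentamethoxyflavone F6. BCl3 with pentamethylbenzene in CH2Cl2 (−78 → 0 °C) should then remove the chelated 5-O-methyl group and both benzyl groups while leaving the other methyl ethers, giving 18.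

Step 8. The hindered tertiary carbinol may resist alkylation, or the basic silver oxide may induce ring opening of the α-hydroxycyclobutenone before methylation is complete. The fallback moves the methylation to after the annulation and sets out from 13. Thermolysis of the free carbinol in degassed refluxing toluene follows the same ring-expansion pathway and should give the hydroquinone 2',5'-bis(benzyloxy)-5,8-dihydroxy-4',6,7-trimethoxyflavone F7, handled under argon (re-reduced with sodium dithionite if any quinone forms). Methylation with one equivalent of MeI and K2CO3 in acetone should then take place at the free 8-OH, since the 5-OH is hydrogen-bonded to the C4 carbonyl, returning to the route at 17.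

**Further compounds**

F1 | step 7 | 2-[2,5-bis(benzyloxy)-4-methoxyphenyl]-6-(chlorozincio)-4H-pyran-4-one | Cl[Zn]c1cc(=O)cc(-c2cc(OCc3ccccc3)c(OC)cc2OCc2ccccc2)o1
F2 | step 7 | 2-[2,5-bis(benzyloxy)-4-methoxyphenyl]-6-iodo-4H-pyran-4-one | Ic1cc(=O)cc(-c2cc(OCc3ccccc3)c(OC)cc2OCc2ccccc2)o1
F3 | step 7 | 2-[2,5-bis(benzyloxy)-4-methoxyphenyl]-6-(chloromagnesio)-4H-pyran-4-one | Cl[Mg]c1cc(=O)cc(-c2cc(OCc3ccccc3)c(OC)cc2OCc2ccccc2)o1
F4 | step 9 | 1-(2-hydroxy-3,4,5,6-tetramethoxyphenyl)ethan-1-one (bought) | CC(=O)c1c(O)c(OC)c(OC)c(OC)c1OC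
F5 | step 9 | (E)-3-[2,5-bis(benzyloxy)-4-methoxyphenyl]-1-(2-hydroxy-3,4,5,6-tetramethoxyphenyl)prop-2-en-1-one | COc1cc(OCc2ccccc2)c(/C=C/C(=O)c2c(O)c(OC)c(OC)c(OC)c2OC)cc1OCc1ccccc1
F6 | step 9 | 2',5'-bis(benzyloxy)-4',5,6,7,8-pentamethoxyflavone | COc1cc(OCc2ccccc2)c(-c2cc(=O)c3c(OC)c(OC)c(OC)c(OC)c3o2)cc1OCc1ccccc1
F7 | step 8 | 2',5'-bis(benzyloxy)-5,8-dihydroxy-4',6,7-trimethoxyflavone | COc1cc(OCc2ccccc2)c(-c2cc(=O)c3c(O)c(OC)c(OC)c(O)c3o2)cc1OCc1ccccc1
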